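Readings and results were generated by integration for substances that don't exist.

I commit to one number for the gamma flask, and I take it straight from the alpha readings. You asked for a quick number, so I start from the last alpha reading and add a tail.

| flask | L | E | time |
|---|---|---|---|
| alpha | 0.150 M | 0.0120 M |  |
| epsilon | 0.0900 M | 0.0120 M |  |
| eta | 0.450 M | 0.0120 M |  |
| theta | 0.150 M | 0.0360 M |  |
| gamma | 0.150 M | 0.0120 M | 23 h |

| run | time / h | [J] / M |
|---|---|---|
| alpha run | 0.25 | 0.0017 |
| alpha run | 0.77 | 0.0121 |
| alpha run | 1.5 | 0.0268 |
| alpha run | 2.3 | 0.0422 |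
| alpha run | 3.3 | 0.0577 |
| alpha run | 4.5 | 0.0632 |
| alpha run | 5.7 | 0.0657 |
| epsilon run | 0.25 | 9 × 10⁻⁴ |
| epsilon run | 0.77 | 0.0043 |
| epsilon run | 1.5 | 0.0115 |
| epsilon run | 2.3 | 0.0172 |
| epsilon run | 3.3 | 0.0235 |
| epsilon run | 4.5 | 0.0290 |
| epsilon run | 5.7 | 0.0306 |
| eta run | 0.25 | 0.0126 |
| eta run | 0.77 | 0.0910 |
| eta run | 1.5 | 0.2571 |
| eta run | 2.3 | 0.3095 |
| eta run | 3.3 | 0.3154 |
| eta run | 4.5 | 0.3162 |
| eta run | 5.7 | 0.3153 |
| theta run | 0.25 | 0.0092 |
| theta run | 0.77 | 0.0313 |
| theta run | 1.5 | 0.0590 |
| theta run | 2.3 | 0.0789 |
| theta run | 3.3 | 0.0893 |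
| theta run | 4.5 | 0.0919 |
| theta run | 5.7 | 0.0939 |

(readings scatter by 8 × 10⁻⁴ M)

* how the opening rate goes with [E] round the charge of the alpha run: the exponent of the rate at two percent of L gone to J
* how the opening rate goes with [L] round the charge of the alpha run: the exponent of the rate at two percent of L gone to J (one fixed amount of J, the same in the runs compared)
* J in the gamma run at 23 h, as a share of the L charged

- Overall: L -> J, with E as catalyst.
- Constant volume, constant temperature.
- An order is taken over about fifteen percent of the charge, up and down.

Follow one molecule of L through a flask: at the end it stands as J, or it doesn't. At the last alpha reading that chance is 43.8 %. It is [J] over the [L] charged, the yield, and I call it the J-share. The J-share is no constant. At the last reading it is 34.0 % in the epsilon run, 70.1 % in the eta run and 62.6 % in the theta run. So I read gamma from alpha, whose charge it repeats.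

The alpha run has not quite stopped. Its last two steps in [J] are 0.00550 M and 0.00250 M, so each step is 0.455 of the one before. If the steps go on shrinking by that factor, they add 0.00208 M, and the J-share becomes 45.2 %. Each reading carries a scatter of 8 × 10⁻⁴ M, so this tail is a rough reading.

For the two orders I reckon nothing myself. The forecast gives 0.85 (0.55 to 1.25) in [E] and 1.6 (1.2 to 2.05) in [L]. For gamma it gives 45 % (43.5 % to 47.5 %), on this ground: “Gamma is an alpha repeat, so it should plateau near 0.068 M, or 45%.” My figure stands 0.20 percentage points above its central value.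

The simulation gives 0.81 in [E], 1.1 in [L] and 45.7 % for gamma.

    E + L → J + E (6.084 M⁻¹ h⁻¹)
    L → Rx (0.3175 h⁻¹)
    L + J → 2 J (8.604 M⁻¹ h⁻¹)

The forecast's order in [L] stands 1.45 times the simulated one. The passing of L into Rx moves the readings by 85 in units of the scatter, root mean square, and it is the branch of the fork that does not end as J. Gamma's J-share stands 1.9 points above the 43.8 % of the last alpha reading. In the theta run the J-share at the last reading is 62.6 %, 1.43 times alpha's, and there the J made comes to half of the L charged at 2.06 h.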